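The constants used here were set for the occasion, and the outcome is calculated.

1. 848 M·s was the number I carried through these flasks. I call it the chain exposure: early on, the fraction of the J charge standing as L is the cube of θ over this number, where the exposure θ is the time integral of [X].

    X ⇌ Z (K1 = 8.1, k1 = 0.0029 /s)
    J + X → J.X (k2 = 0.0066 /M/s)
    X + L → X.L (k3 = 0.0011 /M/s)
    X + J.X → X.J.X (k4 = 2.1 × 10⁻⁴ /M/s)
    E ⇌ X, rate k5*(csat - [X]) (k5 = 7.8 × 10⁻⁴ /s, csat = 52 mM)
    X + X.J.X → L (k6 = 0.0071 /M/s)
the same everywhere: E 52 mM (held); time 50 min

| charge | J |
|---|---|
| noon | 0.12 M |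
| midnight | 0.25 M |
| spring | 0.50 M |
* [L] at the end for noon, midnight, spring, in this order
* the course of these numbers from the first flask to the last (falls all the way / hardly changes / rises, then falls / falls, then rises / rises all the way)
- at the start none of X is dissolved
- "hardly changes" means that all values lie within two and a half points (for a concentration: within two and a half percent of the largest)
- run time (noon): 50 min

2. X attacks J, J.X and X.J.X in turn. Each step is pseudo-first-order on the clock θ, so a chain of 3 steps gives the product of their constants, times θ cubed, over 6.

3. The setting I turned was the J charge, and I began with noon. The total drain on X, dissolving back included, was 0.00447 /s. With Z set aside, my first round gave X 0.00907 M.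

4. I went round again and put back the Z that the first round had made by mid-run. X rose to 0.0122 M. After a lag of 3.73 min, noon had θ = 34.0 M·s.

5. Raising the charge to midnight, the same two rounds gave θ = 27.7 M·s. Raising it to spring gave 20.3 M·s.

6. My shares of the charge were 0.00645%, 0.00349% and 0.00137%. Multiplied by the charges, they gave 7.70 × 10⁻⁶ M, 8.67 × 10⁻⁶ M and 6.86 × 10⁻⁶ M. So my row rose to midnight and then fell.

7. The forecast gave 5.600 × 10⁻⁶ M, 6.900 × 10⁻⁶ M and 6.000 × 10⁻⁶ M, with the shape "rises, then falls". Its ground: "More J adds chain starter but lowers X, which enters cubically". My row stood above it at each flask, with the same shape.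

8. The simulation gave 5.57 × 10⁻⁶ M, 6.83 × 10⁻⁶ M and 5.89 × 10⁻⁶ M: rises, then falls, turning at a J charge of 0.27 M. At noon 81% of the J charge stood unbound at the end, which reads as θ = 31.7 M·s. The chain exposure turns that into a share of 0.00522%, where the noon flask held 0.00464%. In spring, 87.8% of J left reads as θ = 19.8 M·s. With X ⇌ Z left out, spring gave 1.81 × 10⁻⁵ M, and the chain exposure 848 M·s reads that share of the charge as θ = 28.1 M·s.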